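**Early times.** At early times the west run already showed both products: at 6.00 min there was 8.8% of uncatalysed product beside 21.1% of target, a reading of 0.417 for their ratio. I built up the flask below from that run, one process at a time.

- west: substrate 0.10 M; reagent 0.18 M; free catalyst 2 mM; second catalyst 2 mM; run made earlier
- flask: substrate 0.10 M; reagent 0.0900 M; free catalyst 2.0 mM; second catalyst 2.0 mM; time 12 h

west run (percent of the substrate charged)

| time / min | uncatalysed product / % | target / % | substrate / % |
|---|---|---|---|
| 6.00 | 8.8 | 21.1 | 36.9 |
| 20.0 | 11.5 | 38.0 | 3.9 |
| 30.0 | 12.8 | 37.4 | 1.2 |
| 50.0 | 12.5 | 37.9 | 0.2 |
| 80.0 | 12.8 | 37.3 | 0.2 |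

(each reading ± 0.5 percentage points)

- the numbers in the tables scatter with a standard deviation of 0.5 percentage points

1. ratio of uncatalysed product to target at 2.5 min
2. ratio of uncatalysed product to target at 12 h
3. which of uncatalysed product and target there is more of at 12 h

**Main step.** I read the loss of substrate as pseudo-first-order, with rate constant k. The west reading at 6.00 min gave k = 0.166 /min. The free catalyst charge in the flask is the same, so I kept k there, which put 34.0% of the substrate as consumed by 2.5 min.

**One branch.** Next I added the uncatalysed route. The west run ended near 12.7% of uncatalysed product, and I took this route's rate to follow the reagent. That gave my quantity as a reading, β = 0.706 /M: the branch coefficient β, the share of the charged substrate ending as uncatalysed product per unit of reagent charged. For the flask it gave 6.35%, half the west value.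

**The rest.** Target in the west run stopped near 37.5%, and the two products together left about half of the substrate unaccounted for. I could not reckon that sink. With target held at the west value I reckoned a final ratio of 0.169 for the flask; with target lowered in step with reagent I reckoned 0.339. Target led in both reckonings. For the flask at 2.5 min I expected a ratio above 0.417, since that time comes before the west reading and the west ratio was falling; this rested on the west charge, so it was a guess.

**The forecast.** The forecast, holding that “Halving the reagent should favour target”, gave 0.35 at 2.5 min, 0.22 at 12 h, and target ahead.

**The result.** The flask gave 0.604 and 0.213, with target ahead: 29.9% against 6.37% of uncatalysed product, beside my 6.35%.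

    second catalyst + target → spent catalyst (k = 0.150 /M/s)
    substrate + free catalyst → free catalyst + open intermediate (k = 1.20 /M/s)
    substrate + reagent → uncatalysed product (k = 0.00220 /M/s)
    reagent + catalyst intermediate → second catalyst + target (k = 2.30 /M/s)
    second catalyst + open intermediate ⇌ catalyst intermediate (K = 5.50 /M, k = 22.0 /M/s)

In the flask at 0.0756 h the half-life of second catalyst by its step with target was 0.13 h, shorter than the 0.30 h of reagent by its step with catalyst intermediate. At 1.20 h the flask held 0% of its second catalyst charge and >99.9% as spent catalyst, with 61.8% of the substrate charged as open intermediate and 57.5% of the reagent left.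

**Second flask.** For the neighbour flask with 0.22 M of reagent, β gave 15.5% of uncatalysed product. Computed, that flask ended at 15.1%, beside 39.4% of target, a ratio of 0.383.

(The data are simulated on assumed constants; scatter was added.)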